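**Assumption:** the SMILES carries no stereodescriptor, so the hindered 6,8''-biaryl axis is taken as unspecified and the compound is made as drawn (racemic about that axis); there is no stereocentre to set.

**Retrosynthetic overview**
1. Last operation: hydrogenolysis of three benzyl ethers (5-O and 7-O of the 8-linked unit A, 4'-O of the 6-linked unit B).
2. Key disconnection: the pyranone O1–C2 bond of unit A, closed last by a one-flask annulation of a biaryl 2'-hydroxyacetophenone with 4-methoxybenzaldehyde. The only free phenol on that ring lies between the biaryl bond and the acyl group, which fixes the 8-linkage.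
3. Biaryl bond before that: Suzuki–Miyaura union of the 6-boronate of a genkwanin-type flavone (unit B) with a 3-iodo-2-hydroxyacetophenone; both iodides come from phenol-directed iodination.
4. Ring order: pyranone of unit B first (one-pot aroylation/Baker–Venkataraman/cyclodehydration), then the biaryl bond, then the pyranone of unit A.

**Route**

Step 1
Reactants: 1 1-(2,4,6-trihydroxyphenyl)ethan-1-one (used as the monohydrate)
Product: 2 1-[2,4-bis(benzyloxy)-6-hydroxyphenyl]ethan-1-one
Conditions: BnBr (2.1 equiv), K2CO3 (2.5 equiv), DMF, rt, 16 h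
Reagents that add atoms: benzyl bromide, BrCc1ccccc1
Why: Williamson etherification takes the para hydroxyl and one ortho hydroxyl, while the remaining ortho hydroxyl is hydrogen-bonded to the ketone and stays free.

Step 2
Reactants: 2 1-[2,4-bis(benzyloxy)-6-hydroxyphenyl]ethan-1-one
Product: 3 1-[4,6-bis(benzyloxy)-2-hydroxy-3-iodophenyl]ethan-1-one
Conditions: BnNMe3·ICl2 (1.05 equiv), CaCO3 (1.5 equiv), CH2Cl2/MeOH (5:2), rt
Reagents that add atoms: benzyltrimethylammonium dichloroiodate, C[N+](C)(C)Cc1ccccc1.Cl[I-]Cl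
Why: Electrophilic aromatic iodination goes ortho to the free chelated phenol (position 3) and not to the more crowded position between the two benzyloxy groups, as is established for the 4,6-dimethoxy analogue.

Step 3
Reactants: 4 1-(2,6-dihydroxy-4-methoxyphenyl)ethan-1-one, 5 4-(benzyloxy)benzoyl chloride
Product: 8 2-[4-(benzyloxy)phenyl]-5-hydroxy-7-methoxy-4H-chromen-4-one, via aryl ester 6 (not isolated), via beta-diketone 7 (not isolated)
Conditions: 5 (1.2 equiv), K2CO3 (5 equiv), acetone, reflux, 24 h; aq. HCl work-up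
Reagents that add atoms: none
Why: O-aroylation, Baker–Venkataraman acyl shift and cyclodehydration run in one flask, and because the ketone is symmetric either hydroxyl closes the same pyranone while the other remains as the chelated 5-OH.

Step 4
Reactants: 8 2-[4-(benzyloxy)phenyl]-5-hydroxy-7-methoxy-4H-chromen-4-one
Product: 9 2-[4-(benzyloxy)phenyl]-5-hydroxy-6-iodo-7-methoxy-4H-chromen-4-one
Conditions: BnNMe3·ICl2 (1.1 equiv), CaCO3, CH2Cl2/MeOH, rt
Reagents that add atoms: benzyltrimethylammonium dichloroiodate, C[N+](C)(C)Cc1ccccc1.Cl[I-]Cl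
Why: Electrophilic aromatic iodination of a 5-hydroxy-7-methoxyflavone is directed ortho to the free 5-OH and gives the 6-iodide, while the enone-deactivated benzyloxyphenyl ring does not react.

Step 5
Reactants: 9 2-[4-(benzyloxy)phenyl]-5-hydroxy-6-iodo-7-methoxy-4H-chromen-4-one, 3 1-[4,6-bis(benzyloxy)-2-hydroxy-3-iodophenyl]ethan-1-one
Product: 11 6-[3-acetyl-4,6-bis(benzyloxy)-2-hydroxyphenyl]-2-[4-(benzyloxy)phenyl]-5-hydroxy-7-methoxy-4H-chromen-4-one, via pinacol boronate 10 (not isolated)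
Conditions: Pd(OAc)2 (5 mol %), SPhos (10 mol %), B2pin2 (1.2 equiv), KOAc (3 equiv), 1,4-dioxane, 90 °C; then 3 (0.8 equiv), K3PO4 (3 equiv), H2O, 100 °C
Reagents that add atoms: none
Why: Miyaura borylation of the less electron-rich iodide 9 is followed in the same flask by Suzuki–Miyaura coupling with 3 under SPhos-ligated zerovalent palladium, a system suited to tetra-ortho-substituted biaryls and tolerant of chelated phenols; no stereocentre forms and the axis arises without control.

Step 6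
Reactants: 11 6-[3-acetyl-4,6-bis(benzyloxy)-2-hydroxyphenyl]-2-[4-(benzyloxy)phenyl]-5-hydroxy-7-methoxy-4H-chromen-4-one, 12 4-methoxybenzaldehyde
Product: 15 5,7-bis(benzyloxy)-8-{2-[4-(benzyloxy)phenyl]-5-hydroxy-7-methoxy-4-oxo-4H-chromen-6-yl}-2-(4-methoxyphenyl)-4H-chromen-4-one, via chalcone 13 (not isolated), via flavanone 14 (not isolated)
Conditions: 12 (1.5 equiv), pyrrolidine (30 mol %), DMSO, 70 °C; then CF3CO2H (40 mol %), Pd(O2CCF3)2 (10 mol %), 5-nitro-1,10-phenanthroline (20 mol %), O2 (1 atm), 100 °C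
Reagents that add atoms: none
Why: Proposed new method: an amine/palladium relay annulation in one flask, in which pyrrolidine activates 12 as its iminium ion for Claisen–Schmidt condensation with the aryl methyl ketone, the resulting 2'-hydroxychalcone closes reversibly by 6-endo-trig oxa-Michael addition of the only free phenol ortho to the acyl group (the O1–C2 bond, which places the ring oxygen next to the biaryl bond), and divalent palladium then forms the C3 palladium enolate of the flavanone and undergoes beta-hydride elimination, with O2 reoxidising zerovalent palladium, so that the irreversible desaturation drains the chalcone/flavanone equilibrium to the flavone; the closest known reaction types are Kabbe-type amine-mediated flavanone synthesis and aerobic palladium-catalysed dehydrogenation of flavanones and 2'-hydroxydihydrochalcones, and the C2 stereocentre of 14 is erased on desaturation.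

Step 7
Reactants: 15 5,7-bis(benzyloxy)-8-{2-[4-(benzyloxy)phenyl]-5-hydroxy-7-methoxy-4-oxo-4H-chromen-6-yl}-2-(4-methoxyphenyl)-4H-chromen-4-one
Product: 16 8-[5-hydroxy-2-(4-hydroxyphenyl)-7-methoxy-4-oxo-4H-chromen-6-yl]-5,7-dihydroxy-2-(4-methoxyphenyl)-4H-chromen-4-one (CNP0253922.0)
Conditions: H2 (1 atm), 10% Pd/C, THF/MeOH (1:1), rt
Reagents that add atoms: none
Why: Hydrogenolysis cleaves the three aryl benzyl ethers under neutral conditions, leaving the two methyl ethers and both flavone enones intact and causing no acid-promoted pyranone isomerisation (Wessely–Moser).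

**Compound list**
1 | 1-(2,4,6-trihydroxyphenyl)ethan-1-one | CC(=O)c1c(O)cc(O)cc1O | starting material
2 | 1-[2,4-bis(benzyloxy)-6-hydroxyphenyl]ethan-1-one | CC(=O)c1c(O)cc(OCc2ccccc2)cc1OCc1ccccc1 | intermediate
3 | 1-[4,6-bis(benzyloxy)-2-hydroxy-3-iodophenyl]ethan-1-one | CC(=O)c1c(O)c(I)c(OCc2ccccc2)cc1OCc1ccccc1 | intermediate
4 | 1-(2,6-dihydroxy-4-methoxyphenyl)ethan-1-one | CC(=O)c1c(O)cc(OC)cc1O | starting material
5 | 4-(benzyloxy)benzoyl chloride | O=C(Cl)c1ccc(OCc2ccccc2)cc1 | starting material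
6 | 2-acetyl-3-hydroxy-5-methoxyphenyl 4-(benzyloxy)benzoate (not isolated) | CC(=O)c1c(O)cc(OC)cc1OC(=O)c1ccc(OCc2ccccc2)cc1 | intermediate
7 | 1-[4-(benzyloxy)phenyl]-3-(2,6-dihydroxy-4-methoxyphenyl)propane-1,3-dione (not isolated) | COc1cc(O)c(C(=O)CC(=O)c2ccc(OCc3ccccc3)cc2)c(O)c1 | intermediate
8 | 2-[4-(benzyloxy)phenyl]-5-hydroxy-7-methoxy-4H-chromen-4-one | COc1cc(O)c2c(c1)oc(-c1ccc(OCc3ccccc3)cc1)cc2=O | intermediate
9 | 2-[4-(benzyloxy)phenyl]-5-hydroxy-6-iodo-7-methoxy-4H-chromen-4-one | COc1cc2oc(-c3ccc(OCc4ccccc4)cc3)cc(=O)c2c(O)c1I | intermediate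
10 | 2-[4-(benzyloxy)phenyl]-5-hydroxy-7-methoxy-6-(4,4,5,5-tetramethyl-1,3,2-dioxaborolan-2-yl)-4H-chromen-4-one (not isolated) | COc1cc2oc(-c3ccc(OCc4ccccc4)cc3)cc(=O)c2c(O)c1B1OC(C)(C)C(C)(C)O1 | intermediate
11 | 6-[3-acetyl-4,6-bis(benzyloxy)-2-hydroxyphenyl]-2-[4-(benzyloxy)phenyl]-5-hydroxy-7-methoxy-4H-chromen-4-one (racemic axis) | CC(=O)c1c(O)c(-c2c(OC)cc3oc(-c4ccc(OCc5ccccc5)cc4)cc(=O)c3c2O)c(OCc2ccccc2)cc1OCc1ccccc1 | intermediate
12 | 4-methoxybenzaldehyde | COc1ccc(C=O)cc1 | starting material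
13 | 6-{4,6-bis(benzyloxy)-2-hydroxy-3-[(2E)-3-(4-methoxyphenyl)prop-2-enoyl]phenyl}-2-[4-(benzyloxy)phenyl]-5-hydroxy-7-methoxy-4H-chromen-4-one (not isolated) | COc1ccc(/C=C/C(=O)c2c(O)c(-c3c(OC)cc4oc(-c5ccc(OCc6ccccc6)cc5)cc(=O)c4c3O)c(OCc3ccccc3)cc2OCc2ccccc2)cc1 | intermediate
14 | 5,7-bis(benzyloxy)-8-{2-[4-(benzyloxy)phenyl]-5-hydroxy-7-methoxy-4-oxo-4H-chromen-6-yl}-2-(4-methoxyphenyl)-2,3-dihydro-4H-chromen-4-one (racemic at C2, not isolated) | COc1ccc(C2CC(=O)c3c(OCc4ccccc4)cc(OCc4ccccc4)c(-c4c(OC)cc5oc(-c6ccc(OCc7ccccc7)cc6)cc(=O)c5c4O)c3O2)cc1 | intermediate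
15 | 5,7-bis(benzyloxy)-8-{2-[4-(benzyloxy)phenyl]-5-hydroxy-7-methoxy-4-oxo-4H-chromen-6-yl}-2-(4-methoxyphenyl)-4H-chromen-4-one | COc1ccc(-c2cc(=O)c3c(OCc4ccccc4)cc(OCc4ccccc4)c(-c4c(OC)cc5oc(-c6ccc(OCc7ccccc7)cc6)cc(=O)c5c4O)c3o2)cc1 | intermediate
16 | 8-[5-hydroxy-2-(4-hydroxyphenyl)-7-methoxy-4-oxo-4H-chromen-6-yl]-5,7-dihydroxy-2-(4-methoxyphenyl)-4H-chromen-4-one | COc1ccc(-c2cc(=O)c3c(O)cc(O)c(-c4c(OC)cc5oc(-c6ccc(O)cc6)cc(=O)c5c4O)c3o2)cc1 | target

**Totals**
Total step count: 7. Longest linear sequence: 5 steps (steps 1, 2, 5, 6, 7 or steps 3, 4, 5, 6, 7).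

**Steps most likely to fail, with fallbacks**

Step 3 (one-pot aroylation/rearrangement/cyclodehydration; modest yields and 3-aroylflavone by-products are typical). The fallback sets out from 4 and comes back at 8. Claisen–Schmidt condensation of 4 with 4-(benzyloxy)benzaldehyde (KOH, EtOH/H2O, rt) gives (E)-3-[4-(benzyloxy)phenyl]-1-(2,6-dihydroxy-4-methoxyphenyl)prop-2-en-1-one F1. Oxidative cyclisation of this chalcone with catalytic I2 in DMSO at 130 °C then gives 8.

Step 5 (the riskiest known step: a tetra-ortho-substituted coupling in which both partners carry a free ortho phenol, with protodeboronation of 10 as the likely leak). The fallback sets out from 3 and comes back at 15, so the pyranone of unit A is closed before the biaryl bond. Claisen–Schmidt condensation of 3 with 12 (KOH, EtOH, rt) gives (E)-1-[4,6-bis(benzyloxy)-2-hydroxy-3-iodophenyl]-3-(4-methoxyphenyl)prop-2-en-1-one F2. Catalytic I2 in DMSO at 130 °C converts it into 5,7-bis(benzyloxy)-8-iodo-2-(4-methoxyphenyl)-4H-chromen-4-one F3, which has no phenoxide next to the C–I bond. Boronate 10 is then made from 9 as in step 5 but isolated, and coupled with F3 (Pd(OAc)2, SPhos, K3PO4, toluene/H2O, 100 °C). This is the established iodoflavone plus flavone-boronate union and gives 15 directly.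

Step 6 (the proposed new relay annulation; the hindered ketone may condense slowly and the amine may interfere with the palladium stage). The fallback uses known chemistry, sets out from 11 and comes back at 15. The lithium polyanion of 11 (LiN(SiMe3)2, 5 equiv, THF, −78 °C) is C-aroylated with 4-methoxybenzoyl chloride to give 1-{4,6-bis(benzyloxy)-3-[2-(4-(benzyloxy)phenyl)-5-hydroxy-7-methoxy-4-oxo-4H-chromen-6-yl]-2-hydroxyphenyl}-3-(4-methoxyphenyl)propane-1,3-dione F4. Acid cyclodehydration (TsOH·H2O, toluene, 90 °C) closes the same O1–C2 bond without any oxidation and gives 15.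

**Further compounds**
F1 | step 3 | (E)-3-[4-(benzyloxy)phenyl]-1-(2,6-dihydroxy-4-methoxyphenyl)prop-2-en-1-one | COc1cc(O)c(C(=O)/C=C/c2ccc(OCc3ccccc3)cc2)c(O)c1
F2 | step 5 | (E)-1-[4,6-bis(benzyloxy)-2-hydroxy-3-iodophenyl]-3-(4-methoxyphenyl)prop-2-en-1-one | COc1ccc(/C=C/C(=O)c2c(O)c(I)c(OCc3ccccc3)cc2OCc2ccccc2)cc1
F3 | step 5 | 5,7-bis(benzyloxy)-8-iodo-2-(4-methoxyphenyl)-4H-chromen-4-one | COc1ccc(-c2cc(=O)c3c(OCc4ccccc4)cc(OCc4ccccc4)c(I)c3o2)cc1
F4 | step 6 | 1-{4,6-bis(benzyloxy)-3-[2-(4-(benzyloxy)phenyl)-5-hydroxy-7-methoxy-4-oxo-4H-chromen-6-yl]-2-hydroxyphenyl}-3-(4-methoxyphenyl)propane-1,3-dione | COc1ccc(C(=O)CC(=O)c2c(O)c(-c3c(OC)cc4oc(-c5ccc(OCc6ccccc6)cc5)cc(=O)c4c3O)c(OCc3ccccc3)cc2OCc2ccccc2)cc1
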